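The cyclohexane (C1, C10–C14) is not made directly. A cyclopentanol (C14, C10–C13) carrying a 2,3-epoxy side chain on C14 undergoes a semipinacol 1,2-shift of C10 from C14 to C1. This one operation expands the ring, creates the quaternary C1 with inversion, unveils the C14 carbonyl and keeps the C2 carbinol. It exploits the C14(O)–C1(Me)–C2(O) β-hydroxy-ketone array at the ring fusion. The precursor arises by joining a (Z)-alkenyl unit (C15, C1–C4) to a cis-2-ethenyl-3-methylcyclopentanone, then reagent-controlled epoxidation. Later come Nozaki–Hiyama–Kishi coupling at C8–C9, reductive aldol lactonisation, and Horner–Wadsworth–Emmons closure of the ten-membered ring at C5=C6.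

Key step: step 9

Remark: briarane numbering is used for all carbons and α/β refer to the six-membered ring (Me-15 = β); the C14 configuration of 12 and 13 is drawn for attack anti to the C10 ethenyl group and has no consequence, because C14 becomes a carbonyl carbon in step 9.

Step 1
Reactants: 1 (R)-4-(tert-butyldimethylsilyloxy)cyclopent-2-en-1-one
Product: 2 (R)-4-(tert-butyldimethylsilyloxy)-2-iodocyclopent-2-en-1-one
Conditions: I2, pyridine, CH2Cl2, 0 °C to rt
Reagents that add atoms: iodine, [I][I]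
Why: α-Iodination of the enone by conjugate addition of pyridine, iodination of the enolate and elimination (addition–elimination halogenation) leaves the C12 stereocentre untouched.

Step 2
Reactants: 2 (R)-4-(tert-butyldimethylsilyloxy)-2-iodocyclopent-2-en-1-one
Product: 3 (R)-4-(tert-butyldimethylsilyloxy)-2-ethenylcyclopent-2-en-1-one
Conditions: tributyl(vinyl)stannane, Pd2(dba)3 (cat.), AsPh3, CuI (cat.), NMP, rt
Reagents that add atoms: tributyl(vinyl)stannane, C=C[Sn](CCCC)(CCCC)CCCC
Why: Stille coupling of an α-iodoenone under zerovalent palladium catalysis installs the ethenyl group whose inner carbon becomes C9.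

Step 3
Reactants: 3 (R)-4-(tert-butyldimethylsilyloxy)-2-ethenylcyclopent-2-en-1-one
Product: 5 (2S,3R,4R)-4-(tert-butyldimethylsilyloxy)-2-ethenyl-3-methylcyclopentan-1-one, via lithium dienolate 4 (not isolated)
Conditions: Me2CuLi (from MeLi, CuI), Et2O, −78 °C; then methyl salicylate, −78 °C; aq. NH4Cl
Reagents that add atoms: lithium dimethylcuprate, [Li+].C[Cu-]C
Why: Cuprate 1,4-addition occurs anti to the C12 silyloxy group (sets C11), and diastereoselective kinetic protonation of the dienolate at C10 by the bulky chelating phenol from the face opposite the new methyl should give the cis-2,3 ketone (sets C10), which is worked up cold and neutral and used crude.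

Step 4
Reactants: 6 3-(tert-butyldimethylsilyloxy)propanal
Product: 7 (Z)-tert-butyl[(4-iodopent-3-en-1-yl)oxy]dimethylsilane
Conditions: EtPPh3I, n-BuLi, THF; I2, −78 °C; NaN(SiMe3)2, −20 °C; then 6, −78 °C
Reagents that add atoms: ethyltriphenylphosphonium iodide, CC[P+](c1ccccc1)(c1ccccc1)c1ccccc1.[I-]; iodine, [I][I]
Why: Stork–Zhao-type Wittig olefination with the α-iodo ylide is known to give (Z)-2-iodo-2-alkenes, which fixes the geometry of the future C1=C2 unit.

Step 5
Reactants: 7 (Z)-tert-butyl[(4-iodopent-3-en-1-yl)oxy]dimethylsilane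
Product: 8 (Z)-4-iodopent-3-en-1-ol
Conditions: camphor-10-sulfonic acid (cat.), MeOH, 0 °C to rt
Reagents that add atoms: none
Why: Acid-catalysed methanolysis of a primary silyl ether leaves the alkenyl iodide untouched.

Step 6
Reactants: 8 (Z)-4-iodopent-3-en-1-ol
Product: 9 (Z)-5-chloro-2-iodopent-2-ene
Conditions: PPh3, N-chlorosuccinimide, CH2Cl2, 0 °C
Reagents that add atoms: N-chlorosuccinimide, O=C1CCC(=O)N1Cl
Why: Appel-type chlorination of the primary alcohol gives a latent C4 leaving group that should survive organolithium exchange at −78 °C, oxidants, Lewis acid and CrCl2 until step 22.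

Step 7
Reactants: 9 (Z)-5-chloro-2-iodopent-2-ene; 5 (2S,3R,4R)-4-(tert-butyldimethylsilyloxy)-2-ethenyl-3-methylcyclopentan-1-one
Product: 12 (1R,2S,3R,4R)-4-(tert-butyldimethylsilyloxy)-1-[(2Z)-5-chloropent-2-en-2-yl]-2-ethenyl-3-methylcyclopentan-1-ol, via alkenyllithium 10 (not isolated), via alkenylcerium dichloride 11 (not isolated)
Conditions: 9, t-BuLi (2 equiv), Et2O, −78 °C; CeCl3, THF, −78 °C; then 5, −78 °C; aq. NH4Cl
Reagents that add atoms: none
Why: Iodine–lithium exchange retains the alkene geometry and the weakly basic organocerium reagent adds 1,2 to the easily enolised ketone without epimerising C10 (carbonyl addition), so the C14–C1 bond joins the two fragments with the carbinol cis to C3.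

Step 8
Reactants: 12 (1R,2S,3R,4R)-4-(tert-butyldimethylsilyloxy)-1-[(2Z)-5-chloropent-2-en-2-yl]-2-ethenyl-3-methylcyclopentan-1-ol
Product: 13 (1R,2S,3R,4R)-4-(tert-butyldimethylsilyloxy)-1-[(2R,3R)-3-(2-chloroethyl)-2-methyloxiran-2-yl]-2-ethenyl-3-methylcyclopentan-1-ol
Conditions: 1,2:4,5-di-O-isopropylidene-β-D-erythro-2,3-hexodiulo-2,6-pyranose (D-fructose-derived Shi ketone, cat.), KHSO5 (as 2KHSO5·KHSO4·K2SO4), K2CO3, Bu4NHSO4, MeCN/CH2(OMe)2/aq. Na2B4O7 buffer, 0 °C
Reagents that add atoms: potassium peroxymonosulfate, [K+].[O-]S(=O)(=O)OO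
Why: Shi epoxidation through the spiro transition state is reagent-controlled and should deliver oxygen to the face that gives the (2R,3R)-oxirane (sets C2 and the epoxide configuration at C1), while the less electron-rich terminal ethenyl group is left.

Step 9
Reactants: 13 (1R,2S,3R,4R)-4-(tert-butyldimethylsilyloxy)-1-[(2R,3R)-3-(2-chloroethyl)-2-methyloxiran-2-yl]-2-ethenyl-3-methylcyclopentan-1-ol
Product: 14 (2S,3S,4R,5R)-5-(tert-butyldimethylsilyloxy)-2-[(1R)-3-chloro-1-hydroxypropyl]-3-ethenyl-2,4-dimethylcyclohexan-1-one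
Conditions: BF3·OEt2, CH2Cl2, −78 °C
Reagents that add atoms: none
Why: BF3 activates the epoxide oxygen, the C1–O bond ionises at the tertiary carbon, and the antiperiplanar C14–C10 bond migrates to C1 in a concerted 1,2-shift while the carbinol oxygen forms the C14 carbonyl. The closest known reaction type is the Lewis-acid semipinacol rearrangement of tertiary 2,3-epoxy alcohols with ring expansion of a 1-(oxiranyl)cycloalkanol to a 2-(1-hydroxyalkyl)cycloalkanone. No ring is closed by cyclisation; the six-membered ring forms by one-carbon ring enlargement of the cyclopentane, C1 being inserted between C14 and C10. C1 is set by inversion (migration anti to the departing oxygen) from the epoxide configuration of step 8, C2 keeps its epoxide configuration, C10 migrates with retention, and C11 and C12 are untouched. The step needs opening at C1 and not C2, which the tertiary carbinol-flanked epoxide carbon secures, and migration of C10 and not C13, which is favoured because C10 is secondary and allylic. The C14 configuration of 13 is irrelevant since C14 becomes trigonal.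

Step 10
Reactants: 14 (2S,3S,4R,5R)-5-(tert-butyldimethylsilyloxy)-2-[(1R)-3-chloro-1-hydroxypropyl]-3-ethenyl-2,4-dimethylcyclohexan-1-one
Product: 16 (1S,2R,3S,4R,5R)-5-(tert-butyldimethylsilyloxy)-2-[(1R)-3-chloro-1-hydroxypropyl]-3-ethenyl-2,4-dimethylcyclohexan-1-ol, via O-diethylboryl chelate 15 (not isolated)
Conditions: Et2BOMe, THF/MeOH, −78 °C; NaBH4; AcOH; MeOH co-evaporation
Reagents that add atoms: none
Why: Narasaka–Prasad reduction, in which the boron chelate between O2 and the C14 carbonyl occupies the α face so that external hydride adds from the β face, should give the syn-1,3-diol with the 14α-hydroxyl (sets C14).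

Step 11
Reactants: 16 (1S,2R,3S,4R,5R)-5-(tert-butyldimethylsilyloxy)-2-[(1R)-3-chloro-1-hydroxypropyl]-3-ethenyl-2,4-dimethylcyclohexan-1-ol
Product: 17 2,14-di-O-acetyl derivative of 16
Conditions: Ac2O, pyridine, 4-(dimethylamino)pyridine, CH2Cl2, rt
Reagents that add atoms: acetic anhydride, CC(=O)OC(C)=O
Why: Nucleophile-catalysed acetylation installs two of the final acetates, which tolerate every later step.

Step 12
Reactants: 17 2,14-di-O-acetyl derivative of 16
Product: 19 C9 aldehyde (10β-formyl compound derived from 17), via secondary ozonide 18 (not isolated)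
Conditions: O3, CH2Cl2, −78 °C; then PPh3
Reagents that add atoms: ozone, [O-][O+]=O
Why: Ozonolysis of the only C=C bond with reductive work-up gives the aldehyde without base, so the now epimerisable C10 is preserved and the crude product is used at once.

Step 13
Reactants: 20 methyl (S)-2,2-dimethyl-1,3-dioxolane-4-carboxylate
Product: 22 (R)-4-ethynyl-2,2-dimethyl-1,3-dioxolane, via glyceraldehyde acetonide 21 (not isolated)
Conditions: i-Bu2AlH, CH2Cl2, −78 °C; then MeOH, K2CO3, dimethyl (1-diazo-2-oxopropyl)phosphonate, 0 °C to rt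
Reagents that add atoms: dimethyl (1-diazo-2-oxopropyl)phosphonate, CC(=O)C(=[N+]=[N-])P(=O)(OC)OC
Why: Half-reduction of the ester and in-flask Seyferth–Gilbert homologation with the Ohira–Bestmann reagent give the alkyne without isolating the labile aldehyde, and the C7 stereocentre from the chiral pool is retained.

Step 14
Reactants: 22 (R)-4-ethynyl-2,2-dimethyl-1,3-dioxolane
Product: 24 (S)-4-(1-iodoethenyl)-2,2-dimethyl-1,3-dioxolane, via alkenylalane 23 (not isolated)
Conditions: NiCl2(dppp) (cat.), i-Bu2AlH, THF, 0 °C to rt; then N-iodosuccinimide, 0 °C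
Reagents that add atoms: N-iodosuccinimide, O=C1CCC(=O)N1I
Why: Nickel-catalysed α-selective (Markovnikov) hydroalumination of the terminal alkyne and iodinolysis of the C–Al bond give the 1,1-disubstituted alkenyl iodide that carries C8.

Step 15
Reactants: 24 (S)-4-(1-iodoethenyl)-2,2-dimethyl-1,3-dioxolane
Product: 25 (S)-3-iodobut-3-ene-1,2-diol
Conditions: AcOH/H2O, 40 °C
Reagents that add atoms: none
Why: Acid hydrolysis of the isopropylidene acetal frees the C6 and C7 hydroxyls.

Step 16
Reactants: 25 (S)-3-iodobut-3-ene-1,2-diol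
Product: 26 (S)-1-(tert-butyldimethylsilyloxy)-3-iodobut-3-en-2-ol
Conditions: TBSCl, imidazole, CH2Cl2, −20 °C
Reagents that add atoms: tert-butyldimethylsilyl chloride, CC(C)(C)[Si](C)(C)Cl
Why: Silylation is selective for the primary C6 hydroxyl on steric grounds.

Step 17
Reactants: 26 (S)-1-(tert-butyldimethylsilyloxy)-3-iodobut-3-en-2-ol
Product: 27 (S)-1-(tert-butyldimethylsilyloxy)-3-iodobut-3-en-2-yl prop-2-enoate
Conditions: acryloyl chloride, i-Pr2NEt, CH2Cl2, −40 to 0 °C
Reagents that add atoms: acryloyl chloride, C=CC(=O)Cl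
Why: O-Acylation places on O7 the acrylate that will become C17, C18 and C19 of the lactone.

Step 18
Reactants: 19 C9 aldehyde (10β-formyl compound derived from 17); 27 (S)-1-(tert-butyldimethylsilyloxy)-3-iodobut-3-en-2-yl prop-2-enoate
Product: 29 allylic alcohol with (9R)-hydroxyl and C8 exo-methylene, via alkenylchromium dichloride 28 (not isolated)
Conditions: CrCl2, NiCl2 (cat.), DMSO/THF, rt
Reagents that add atoms: none
Why: Nozaki–Hiyama–Kishi coupling (oxidative addition to zerovalent nickel, transmetalation to trivalent chromium, carbonyl addition) is non-basic and tolerates esters and the alkyl chloride, and Felkin–Anh attack anti to the quaternary C1 with C11 as the medium group should give the (9R)-alcohol (sets C9).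

Step 19
Reactants: 29 allylic alcohol with (9R)-hydroxyl and C8 exo-methylene
Product: 30 9-O-acetyl derivative of 29
Conditions: Ac2O, pyridine, 4-(dimethylamino)pyridine, CH2Cl2, 0 °C
Reagents that add atoms: acetic anhydride, CC(=O)OC(C)=O
Why: Acetylation installs the final C9 acetate and prevents later lactol formation with C6.

Step 20
Reactants: 30 9-O-acetyl derivative of 29
Product: 32 C8 ketone flanked by the C7 acrylate and the C9 acetate, via secondary ozonide 31 (not isolated)
Conditions: O3, CH2Cl2, −78 °C (Sudan Red 7B end point); then Me2S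
Reagents that add atoms: ozone, [O-][O+]=O
Why: Ozonolysis is expected to cleave the non-conjugated 1,1-disubstituted C8 methylene much faster than the electron-poor acrylate double bond when stopped at the indicator end point.

Step 21
Reactants: 32 C8 ketone flanked by the C7 acrylate and the C9 acetate
Product: 34 β-hydroxy-γ-lactone (7S,8R,9R,17R by CIP; 8-OH cis to C6 and to Me-18), via copper enolate 33 (not isolated)
Conditions: [(Ph3P)CuH]6, toluene/THF, −40 to 0 °C; aq. NH4Cl
Reagents that add atoms: none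
Why: Copper hydride conjugate reduction of the acrylate gives a propionate enolate that adds to the C8 ketone in a reductive aldol cyclisation, the five-membered closure placing C6 and the bulky C9 branch trans (sets C8) and the chelated enolate putting Me-18 cis to the new hydroxyl (sets C17), which is also the less crowded, base-equilibratable epimer.

Step 22
Reactants: 34 β-hydroxy-γ-lactone
Product: 36 C5 dimethyl phosphonate methyl ester (both C5 epimers), via primary iodide 35 (not isolated)
Conditions: trimethyl phosphonoacetate, NaH, DMF, 0 °C; then 34, NaI, 60 °C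
Reagents that add atoms: trimethyl phosphonoacetate, COC(=O)CP(=O)(OC)OC
Why: Finkelstein-assisted SN2 alkylation of the stabilised phosphonoacetate anion at the primary C4 is too weakly basic to disturb lactone, acetates or the tertiary alcohol, and the C5 mixture is removed in step 25.

Step 23
Reactants: 36 C5 dimethyl phosphonate methyl ester
Product: 37 6,8,12-triol
Conditions: HF·pyridine, pyridine/THF, 0 °C to rt
Reagents that add atoms: none
Why: Buffered fluoride cleaves both silyl ethers while acetates, lactone and phosphonate are stable.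

Step 24
Reactants: 37 6,8,12-triol
Product: 38 C6 aldehyde
Conditions: 2,2,6,6-tetramethylpiperidine-1-oxyl (cat.), PhI(OAc)2, CH2Cl2, rt
Reagents that add atoms: none
Why: Oxoammonium oxidation is selective for the primary C6 hydroxyl over the secondary C12 and tertiary C8 hydroxyls.

Step 25
Reactants: 38 C6 aldehyde
Product: 39 12-O-deacetyl target (ten-membered ring closed)
Conditions: LiCl, i-Pr2NEt, MeCN, high dilution, rt
Reagents that add atoms: none
Why: Intramolecular Horner–Wadsworth–Emmons olefination under Masamune–Roush conditions should close the ring at C5=C6 because the favoured E enoate (ester trans to C7) is the in-ring cis alkene a ten-membered ring accommodates, and the mild amine base spares C7 and the β-hydroxy lactone.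

Step 26
Reactants: 39 12-O-deacetyl target
Product: 40 CNP0230222.1
Conditions: Ac2O, pyridine, 4-(dimethylamino)pyridine (cat.), CH2Cl2, 0 °C to rt
Reagents that add atoms: acetic anhydride, CC(=O)OC(C)=O
Why: Acetylation of the secondary C12 hydroxyl completes the tetraacetate, while the hindered tertiary C8 hydroxyl is expected to stay free.

Compound list

1 | (R)-4-(tert-butyldimethylsilyloxy)cyclopent-2-en-1-one | O=C1C=C[C@H](O[Si](C)(C)C(C)(C)C)C1 | starting material
2 | (R)-4-(tert-butyldimethylsilyloxy)-2-iodocyclopent-2-en-1-one | O=C1C([I])=C[C@H](O[Si](C)(C)C(C)(C)C)C1 | intermediate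
3 | (R)-4-(tert-butyldimethylsilyloxy)-2-ethenylcyclopent-2-en-1-one | O=C1C(C=C)=C[C@H](O[Si](C)(C)C(C)(C)C)C1 | intermediate
4 | lithium (3R,4R)-4-(tert-butyldimethylsilyloxy)-2-ethenyl-3-methylcyclopent-1-en-1-olate | [Li]OC1=C(C=C)[C@@H](C)[C@H](O[Si](C)(C)C(C)(C)C)C1 | intermediate (not isolated)
5 | (2S,3R,4R)-4-(tert-butyldimethylsilyloxy)-2-ethenyl-3-methylcyclopentan-1-one (2,3-cis, 3,4-trans) | O=C1[C@@H](C=C)[C@@H](C)[C@H](O[Si](C)(C)C(C)(C)C)C1 | intermediate
6 | 3-(tert-butyldimethylsilyloxy)propanal | O=CCCO[Si](C)(C)C(C)(C)C | starting material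
7 | (Z)-tert-butyl[(4-iodopent-3-en-1-yl)oxy]dimethylsilane | C/C([I])=C/CCO[Si](C)(C)C(C)(C)C | intermediate
8 | (Z)-4-iodopent-3-en-1-ol | C/C([I])=C/CCO | intermediate
9 | (Z)-5-chloro-2-iodopent-2-ene | C/C([I])=C/CCCl | intermediate
10 | (5-chloropent-2-en-2-yl)lithium, Li cis to the chloroethyl chain | C/C([Li])=C/CCCl | intermediate (not isolated)
11 | dichloro(5-chloropent-2-en-2-yl)cerium, same geometry | C/C([Ce](Cl)Cl)=C/CCCl | intermediate (not isolated)
12 | (1R,2S,3R,4R)-4-(tert-butyldimethylsilyloxy)-1-[(2Z)-5-chloropent-2-en-2-yl]-2-ethenyl-3-methylcyclopentan-1-ol | C/C(=C/CCCl)[C@]1(O)[C@@H](C=C)[C@@H](C)[C@H](O[Si](C)(C)C(C)(C)C)C1 | intermediate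
13 | (1R,2S,3R,4R)-4-(tert-butyldimethylsilyloxy)-1-[(2R,3R)-3-(2-chloroethyl)-2-methyloxiran-2-yl]-2-ethenyl-3-methylcyclopentan-1-ol | C[C@]1(O[C@@H]1CCCl)[C@]2(O)[C@@H](C=C)[C@@H](C)[C@H](O[Si](C)(C)C(C)(C)C)C2 | intermediate
14 | (2S,3S,4R,5R)-5-(tert-butyldimethylsilyloxy)-2-[(1R)-3-chloro-1-hydroxypropyl]-3-ethenyl-2,4-dimethylcyclohexan-1-one (C14 ketone; Me-15 β, H-10 α, Me-20 β, 12-OTBS α) | C=C[C@H]1[C@@H](C)[C@H](O[Si](C)(C)C(C)(C)C)CC(=O)[C@]1(C)[C@H](O)CCCl | intermediate
15 | O2-diethylboryl derivative (boron chelate) of 14 | C=C[C@H]1[C@@H](C)[C@H](O[Si](C)(C)C(C)(C)C)CC(=O)[C@]1(C)[C@H](OB(CC)CC)CCCl | intermediate (not isolated)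
16 | (1S,2R,3S,4R,5R)-5-(tert-butyldimethylsilyloxy)-2-[(1R)-3-chloro-1-hydroxypropyl]-3-ethenyl-2,4-dimethylcyclohexan-1-ol (14α-OH, syn to 2-OH) | C=C[C@H]1[C@@H](C)[C@H](O[Si](C)(C)C(C)(C)C)C[C@H](O)[C@]1(C)[C@H](O)CCCl | intermediate
17 | 2,14-di-O-acetyl derivative of 16 | C=C[C@H]1[C@@H](C)[C@H](O[Si](C)(C)C(C)(C)C)C[C@H](OC(C)=O)[C@]1(C)[C@H](OC(C)=O)CCCl | intermediate
18 | 1,2,4-trioxolane (secondary ozonide) of 17 at the ethenyl group | C1OC(OO1)[C@H]2[C@@H](C)[C@H](O[Si](C)(C)C(C)(C)C)C[C@H](OC(C)=O)[C@]2(C)[C@H](OC(C)=O)CCCl | intermediate (not isolated)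
19 | C9 aldehyde: 10β-formyl cyclohexane with Me-15 β, (2R)-CH(OAc)CH2CH2Cl α at C1, Me-20 β, 12α-OTBS, 14α-OAc | O=C[C@H]1[C@@H](C)[C@H](O[Si](C)(C)C(C)(C)C)C[C@H](OC(C)=O)[C@]1(C)[C@H](OC(C)=O)CCCl | intermediate
20 | methyl (S)-2,2-dimethyl-1,3-dioxolane-4-carboxylate | COC(=O)[C@@H]1COC(C)(C)O1 | starting material
21 | (S)-2,2-dimethyl-1,3-dioxolane-4-carbaldehyde | O=C[C@@H]1COC(C)(C)O1 | intermediate (not isolated)
22 | (R)-4-ethynyl-2,2-dimethyl-1,3-dioxolane | C#C[C@@H]1COC(C)(C)O1 | intermediate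
23 | diisobutyl{1-[(S)-2,2-dimethyl-1,3-dioxolan-4-yl]ethenyl}alane | C=C([Al](CC(C)C)CC(C)C)[C@@H]1COC(C)(C)O1 | intermediate (not isolated)
24 | (S)-4-(1-iodoethenyl)-2,2-dimethyl-1,3-dioxolane | C=C([I])[C@@H]1COC(C)(C)O1 | intermediate
25 | (S)-3-iodobut-3-ene-1,2-diol | C=C([I])[C@@H](O)CO | intermediate
26 | (S)-1-(tert-butyldimethylsilyloxy)-3-iodobut-3-en-2-ol | C=C([I])[C@@H](O)CO[Si](C)(C)C(C)(C)C | intermediate
27 | (S)-1-(tert-butyldimethylsilyloxy)-3-iodobut-3-en-2-yl prop-2-enoate | C=C([I])[C@@H](OC(=O)C=C)CO[Si](C)(C)C(C)(C)C | intermediate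
28 | alkenylchromium dichloride derived from 27 (CrCl2 in place of iodine) | C=C([Cr](Cl)Cl)[C@@H](OC(=O)C=C)CO[Si](C)(C)C(C)(C)C | intermediate (not isolated)
29 | coupling product: (9R)-allylic alcohol, C8 exo-methylene, C7 acrylate (7R by CIP), C6 OTBS, core as in 19 | CC(C)(C)[Si](C)(C)OC[C@H](OC(=O)C=C)C(=C)[C@H](O)[C@H]1[C@@H](C)[C@H](O[Si](C)(C)C(C)(C)C)C[C@H](OC(C)=O)[C@]1(C)[C@H](OC(C)=O)CCCl | intermediate
30 | 9-O-acetyl derivative of 29 | CC(C)(C)[Si](C)(C)OC[C@H](OC(=O)C=C)C(=C)[C@H](OC(C)=O)[C@H]1[C@@H](C)[C@H](O[Si](C)(C)C(C)(C)C)C[C@H](OC(C)=O)[C@]1(C)[C@H](OC(C)=O)CCCl | intermediate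
31 | spiro-1,2,4-trioxolane (secondary ozonide) of 30 at the C8 methylene | CC(C)(C)[Si](C)(C)OC[C@H](OC(=O)C=C)C1(OCOO1)[C@H](OC(C)=O)[C@H]2[C@@H](C)[C@H](O[Si](C)(C)C(C)(C)C)C[C@H](OC(C)=O)[C@]2(C)[C@H](OC(C)=O)CCCl | intermediate (not isolated)
32 | C8 ketone with (7S)-acryloyloxy and (9R)-acetoxy groups | CC(C)(C)[Si](C)(C)OC[C@H](OC(=O)C=C)C(=O)[C@H](OC(C)=O)[C@H]1[C@@H](C)[C@H](O[Si](C)(C)C(C)(C)C)C[C@H](OC(C)=O)[C@]1(C)[C@H](OC(C)=O)CCCl | intermediate
33 | copper propionate enolate of 32 on O7 | CC(C)(C)[Si](C)(C)OC[C@H](OC(O[Cu])=CC)C(=O)[C@H](OC(C)=O)[C@H]1[C@@H](C)[C@H](O[Si](C)(C)C(C)(C)C)C[C@H](OC(C)=O)[C@]1(C)[C@H](OC(C)=O)CCCl | intermediate (not isolated)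
34 | β-hydroxy-α-methyl-γ-lactone (7S,8R,9R,17R by CIP), C6 OTBS, C4 chloride | CC(C)(C)[Si](C)(C)OC[C@@H]2OC(=O)[C@H](C)[C@@]2(O)[C@H](OC(C)=O)[C@H]1[C@@H](C)[C@H](O[Si](C)(C)C(C)(C)C)C[C@H](OC(C)=O)[C@]1(C)[C@H](OC(C)=O)CCCl | intermediate
35 | C4 iodide corresponding to 34 | CC(C)(C)[Si](C)(C)OC[C@@H]2OC(=O)[C@H](C)[C@@]2(O)[C@H](OC(C)=O)[C@H]1[C@@H](C)[C@H](O[Si](C)(C)C(C)(C)C)C[C@H](OC(C)=O)[C@]1(C)[C@H](OC(C)=O)CCI | intermediate (not isolated)
36 | C5 dimethyl phosphonate methyl ester (C5 epimers) | CC(C)(C)[Si](C)(C)OC[C@@H]2OC(=O)[C@H](C)[C@@]2(O)[C@H](OC(C)=O)[C@H]1[C@@H](C)[C@H](O[Si](C)(C)C(C)(C)C)C[C@H](OC(C)=O)[C@]1(C)[C@H](OC(C)=O)CCC(C(=O)OC)P(=O)(OC)OC | intermediate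
37 | 6,8,12-triol of 36 | OC[C@@H]2OC(=O)[C@H](C)[C@@]2(O)[C@H](OC(C)=O)[C@H]1[C@@H](C)[C@H](O)C[C@H](OC(C)=O)[C@]1(C)[C@H](OC(C)=O)CCC(C(=O)OC)P(=O)(OC)OC | intermediate
38 | C6 aldehyde of 37 | O=C[C@@H]2OC(=O)[C@H](C)[C@@]2(O)[C@H](OC(C)=O)[C@H]1[C@@H](C)[C@H](O)C[C@H](OC(C)=O)[C@]1(C)[C@H](OC(C)=O)CCC(C(=O)OC)P(=O)(OC)OC | intermediate
39 | 12-O-deacetyl target (5E; 12α-OH) | COC(=O)/C1=C/[C@@H]2OC(=O)[C@H](C)[C@@]2(O)[C@H](OC(C)=O)[C@H]2[C@@H](C)[C@H](O)C[C@H](OC(C)=O)[C@]2(C)[C@H](OC(C)=O)CC1 | intermediate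
40 | CNP0230222.1 (1S,2R,5E,7S,8S,9R,10S,11R,12R,14S,17R) | COC(=O)/C1=C/[C@@H]2OC(=O)[C@H](C)[C@@]2(O)[C@H](OC(C)=O)[C@H]2[C@@H](C)[C@H](OC(C)=O)C[C@H](OC(C)=O)[C@]2(C)[C@H](OC(C)=O)CC1 | target

Total step count: 26. Longest linear sequence: 18 steps (steps 1–3, 7–12 and 18–26; the branch through steps 4–6 is equally long).

Steps most likely to fail

1. Step 9. The opening may become stepwise, giving a free tertiary C1 cation that erodes the anti-stereospecific shift, lets the C13 methylene migrate, or eliminates to allylic alcohols. The fallback sets out from 13. The tertiary hydroxyl would be silylated (Me3SiCl, imidazole, DMF) to the epoxy trimethylsilyl ether F1. Treatment with TiCl4 in CH2Cl2 at −78 °C should then bring about the Suzuki–Tsuchihashi rearrangement, in which the titanium-bound epoxide and the silyloxy donor enforce a concerted anti shift of C10 through a silyloxocarbenium ion. Aqueous work-up removes the silyl group and the route is rejoined at 14.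

2. Step 25. Oligomerisation may outrun closure of the strained ten-membered ring, and the base may epimerise C7 or cause β-elimination of the C8 hydroxyl. The fallback sets out from 36 and moves the ring closure to olefin metathesis. Intermolecular Horner–Wadsworth–Emmons reaction with paraformaldehyde (LiCl, i-Pr2NEt, MeCN) would give the α-methylene ester F2. HF·pyridine would give the triol F3, and 2,2,6,6-tetramethylpiperidine-1-oxyl/PhI(OAc)2 the aldehyde F4. Takai–Lombardo methylenation (Zn, CH2I2, TiCl4) would give the C7 ethenyl compound F5. Ring-closing metathesis with second-generation Hoveyda–Grubbs catalyst in hot dilute toluene should then give the in-ring cis enoate and rejoin the route at 39.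

3. Step 3. The doubly activated C10 proton may epimerise to the trans ketone during quench or isolation, or the dienolate may be protonated at the γ-carbon to give the conjugated ethylidene ketone. The fallback sets out from 3. The cuprate enolate 4 would be trapped with Me3SiCl/Et3N as the trimethylsilyl dienol ether F6 and isolated without aqueous base. Low-temperature protonation in toluene with a Lewis acid-assisted Brønsted acid (SnCl4·BINOL, antipode matched to the substrate) is a reagent-controlled protonation of a neutral enol ether and should deliver the proton to the face opposite the C11 methyl. The route is rejoined at 5, which is taken directly into step 7.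

Further compounds

F1 | step 9 | O14-trimethylsilyl ether of epoxy alcohol 13 | C[C@]1(O[C@@H]1CCCl)[C@]2(O[Si](C)(C)C)[C@@H](C=C)[C@@H](C)[C@H](O[Si](C)(C)C(C)(C)C)C2
F2 | step 25 | α-methylene methyl ester from 36 (C5=CH2) | CC(C)(C)[Si](C)(C)OC[C@@H]2OC(=O)[C@H](C)[C@@]2(O)[C@H](OC(C)=O)[C@H]1[C@@H](C)[C@H](O[Si](C)(C)C(C)(C)C)C[C@H](OC(C)=O)[C@]1(C)[C@H](OC(C)=O)CCC(=C)C(=O)OC
F3 | step 25 | 6,8,12-triol of F2 | OC[C@@H]2OC(=O)[C@H](C)[C@@]2(O)[C@H](OC(C)=O)[C@H]1[C@@H](C)[C@H](O)C[C@H](OC(C)=O)[C@]1(C)[C@H](OC(C)=O)CCC(=C)C(=O)OC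
F4 | step 25 | C6 aldehyde of F3 | O=C[C@@H]2OC(=O)[C@H](C)[C@@]2(O)[C@H](OC(C)=O)[C@H]1[C@@H](C)[C@H](O)C[C@H](OC(C)=O)[C@]1(C)[C@H](OC(C)=O)CCC(=C)C(=O)OC
F5 | step 25 | C7 ethenyl diene for ring-closing metathesis | C=C[C@@H]2OC(=O)[C@H](C)[C@@]2(O)[C@H](OC(C)=O)[C@H]1[C@@H](C)[C@H](O)C[C@H](OC(C)=O)[C@]1(C)[C@H](OC(C)=O)CCC(=C)C(=O)OC
F6 | step 3 | trimethylsilyl dienol ether of 5 | C[Si](C)(C)OC1=C(C=C)[C@@H](C)[C@H](O[Si](C)(C)C(C)(C)C)C1
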